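Compound numbers used below are those of the compound list after the steps.

## Analysis of the target

Target 13 is an open-chain compound: a tridecane chain, numbered from the benzylic carbon C1, that carries a 3,5-dihydroxyphenyl ring on C1, an acetoxy group on C2 and a ketone at C8; the benzene ring is the only ring. C2 is the only stereocentre and has the (R) configuration (priorities O > C1 > C3 > H), so only absolute configuration has to be controlled. The sensitive groups are the free resorcinol (electron-rich, acidic, easily acylated and oxidised), the secondary acetate (cleaved by base and nucleophiles) and the dialkyl ketone at C8. Two things make the synthesis harder than its size suggests. First, C2 lies between two methylene groups, C1 and C3, so the two substituents a reagent must tell apart are sterically alike, and reagent-controlled reduction or resolution has little to work with. Second, three oxygen atoms could carry the acetyl group and only the aliphatic one does, while the C8 carbonyl is at the same oxidation level as the carbonyl from which C2 is most simply made. The strategy rests on this last point: in the 2,8-diketone the C2 carbonyl carries the resorcinol-benzyl arm on C1, whereas the C8 carbonyl lies between two unbranched alkyl arms, and an enzyme active site can read that difference both for the choice of carbonyl and for the choice of face.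

## Retrosynthetic reasoning

**13 to 12 to 11 (acyl C–O bonds).** Placing one acetyl group on the C2 oxygen of triol 11 in the presence of two phenols is not dependable in the acylation direction. The reverse selection is dependable, because aryl esters are far better acyl donors than alkyl esters. Target 13 is therefore traced to triacetate 12, from which the two aryl acetates are removed, and 12 to triol 11 by exhaustive acetylation. Two steps are spent, but no extra protecting group is carried and the C2–O bond is never broken, so the configuration is safe.

**11 to 10 (the C2–H bond, key disconnection).** Removing the hydride from C2 leads to the achiral diketone 10. This cut removes the only stereocentre, so everything before it is achiral chemistry. The forward reaction is a cofactor-dependent ketoreductase reduction that must choose C2 over C8, deliver hydride to the Si face of C2, and tolerate the free resorcinol. The phenols are left free in 10 on purpose: they make the substrate soluble in buffer and save a deprotection after the stereocentre is set. The C2 and C8 carbonyls are in a 1,7-relationship and could close a six-membered aldol ring under strong base, so no basic step is placed on any compound in which both ketones are free.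

**10 to 9 (two O–benzyl bonds).** The phenols are carried as benzyl ethers because these come with the commercial arene 6, survive organomagnesium reagents and aqueous acid, and are removed by hydrogenolysis under neutral conditions that leave both ketones alone.

**9 to 8 to 5 + 6 (the C1–C2 bond).** C2 is a carbonyl carbon in 9, so it can come from an acyl donor, and C1 with its ring is available as benzyl bromide 6, which is converted into Grignard reagent 7. Cutting C2–C3 instead would need an arylacetyl donor with acidic α-protons and a functionalised alkyl organometallic, both less convenient. Weinreb amide 5 is the acyl donor, so the addition stops at the ketone. The C8 carbonyl must be masked during this step; it is present as the dioxolane in 5 and in adduct 8, and 8 is unmasked to 9 in the acidic quench of the same operation.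

**5 to 4 to 3 (functional group changes).** Amide 5 comes from methyl ester 4 by direct aminolysis with a metal amide, and 4 comes from keto ester 3 by ketalisation. The dioxolane is installed before the amide is made because the basic magnesium reagents of both following steps would add to or enolise a free ketone.

**3 to 1 + 2 (the C8–C9 bond).** The C7 diacid derivative 1 has its two ends already differentiated as acid chloride and methyl ester. Catalysed acylation of Grignard reagent 2 at the acid chloride makes the C8 ketone and leaves the ester as the future C2.

## Alternatives that were turned down

**Alternative 1:** The benzene ring is taken apart instead of the side chain. Two ring C–C bonds are cut, so that the resorcinol is traced to the open-chain methyl enone (R,E)-6-(tert-butyldimethylsilyloxy)-11-(2-pentyl-1,3-dioxolan-2-yl)undec-3-en-2-one (A2) and a malonate diester.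
- Forward key step: the malonate anion adds to the β-carbon of A2 and the methyl ketone enolate then closes onto one ester group (Michael addition, then Claisen condensation). This gives the cyclohexane-1,3-dione ester A1, which must still be dehydrogenated and decarboxylated to reach the aromatic ring.
- For: the 1,3,5-pattern of the ring is correct by construction, the reagents are bulk chemicals, and no benzyl ethers or hydrogenation are needed. On the cost of the arene this alternative is stronger than the chosen route.
- Against: the step creates no stereocentre that survives, so C2 must be set earlier by a separate asymmetric step and carried as a silyl ether through alkoxide conditions. There, deprotonation of A2 at the γ-carbon opens a vinylogous elimination of the silyloxy group. Aromatisation of A1 needs an oxidation and an ester cleavage harsher than the rest of the molecule tolerates, and the C8 ketone must stay masked throughout.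
- Comparison: the step count is clearly higher, because the enone, the stereocentre, the ring, the aromatisation, two deprotections and the acetylation are separate operations. The chosen route buys the ring ready-made in 6 and spends its effort on C2 alone.

**Alternative 2:** Two bonds are cut at once, C2–C3 and aryl–C1.
- Forward key step: the primary alkyllithium A4 (the C3–C13 portion with C8 as its dioxolane) adds to vinylboronic acid pinacol ester A5 to give a boron ate complex. Palladium catalysis with a chiral diphosphine ligand couples this with aryl triflate A6: oxidative addition, coordination of the vinyl group and 1,2-migration of the alkyl group from boron to carbon give the secondary boronate A3, which is then oxidised with retention to the alcohol.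
- For: two skeletal bonds and the stereocentre arise in one catalytic step from three simple pieces. There is only one reactive site, so no site selectivity is needed, and the stereochemical outcome of this reaction class with primary migrating groups is predictable. On convergence and on predictability it is at least as strong as the chosen route.
- Against: A4 must be generated by halogen–lithium exchange at low temperature from an iodide that itself takes several steps. The ketone stays protected, A3 must be oxidised, acetylated and deprotected twice, and a precious-metal catalyst with an expensive chiral ligand is consumed in the stereo-defining step.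
- Comparison: the step count is about the same or slightly higher. The chosen route offers instead an achiral, robust sequence up to 10, no cryogenic organolithium chemistry, and a stereo-defining step in water at ambient temperature on the unprotected substrate. Its price is that the enzyme must be found by screening.

**Alternative 3:** The chain is cut at C5–C6.
- Forward key step: the primary radical generated at C5 from iodide A8, with a silane chain carrier and an azo initiator, adds to the terminal carbon of oct-1-en-3-one (A9). Reduction of the adduct radical gives A7, the dibenzyl ether of the target, which needs only hydrogenolysis.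
- For: the C8 ketone arrives unprotected, radical conditions leave the acetate and benzyl ethers alone, and one step follows the key step. In the length of the endgame and in avoiding any ketal it is stronger than the chosen route.
- Against: the stereocentre is not made by this step, so A8 must be built as a single enantiomer beforehand (chiral epoxide opening, acetylation, unmasking and iodination of a C5 alcohol), which is where most of the steps go. The C5 radical can abstract a benzylic hydrogen from C1 through a six-membered transition state, and this 1,5-hydrogen shift competes with intermolecular addition. The vinyl ketone A9 telomerises and must be used in excess, and a stoichiometric silane is needed.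
- Comparison: the chosen route sets the stereocentre last instead of first, with isopropanol as the only stoichiometric reagent in that step, at the cost of carrying the C8 ketone as a dioxolane through two steps.

Key step: step 6

Assumption: the ketoreductase is taken from a commercial panel of engineered NADPH-dependent short-chain dehydrogenases. Which member is used is decided by screening, so it is described by the selectivity it must show and not by a name.

## Route

Step 1
Reactants: 1 methyl 7-chloro-7-oxoheptanoate; 2 pentylmagnesium bromide
Product: 3 methyl 7-oxododecanoate
Conditions: Fe(acac)3 (3 mol%), THF, −78 °C, 2 (1.05 equiv) added slowly; aqueous NH4Cl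
Reagents that add atoms: none
Why: Iron-catalysed acylation of a Grignard reagent by an acid chloride (cross-coupling at the acyl carbon); the low-valent iron species formed from Fe(acac)3 should turn over at −78 °C much faster than 2 adds to the methyl ester or to the ketone being formed, so a single C–C bond is made at the chloride carbon.

Step 2
Reactants: 3 methyl 7-oxododecanoate
Product: 4 methyl 6-(2-pentyl-1,3-dioxolan-2-yl)hexanoate
Conditions: 1,2-bis(trimethylsilyloxy)ethane (1.5 equiv), Me3SiOTf (2 mol%), CH2Cl2, −78 to −20 °C; pyridine quench
Reagents that add atoms: 1,2-bis(trimethylsilyloxy)ethane, C[Si](C)(C)OCCO[Si](C)(C)C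
Why: Noyori ketalisation, in which the silyl triflate activates the ketone and the bis-silyl ether delivers the diol with loss of hexamethyldisiloxane; the medium is aprotic and free of diol, so the methyl ester cannot transesterify. The dioxolane is needed because the magnesium reagents of steps 3 and 4 would add to or enolise a free C8 ketone.

Step 3
Reactants: 4 methyl 6-(2-pentyl-1,3-dioxolan-2-yl)hexanoate
Product: 5 N-methoxy-N-methyl-6-(2-pentyl-1,3-dioxolan-2-yl)hexanamide
Conditions: MeNH(OMe)·HCl (1.5 equiv), iPrMgCl (3.0 equiv), THF, −20 to 0 °C; aqueous NH4Cl
Reagents that add atoms: N,O-dimethylhydroxylamine hydrochloride, CNOC.Cl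
Why: Direct conversion of an ester into a Weinreb amide: iPrMgCl turns the hydroxylamine salt into its chloromagnesium amide, which acylates on the ester at low temperature. The dioxolane is inert to base, and the hindered iPrMgCl does not add to the product amide at this temperature.

Step 4
Reactants: 5 N-methoxy-N-methyl-6-(2-pentyl-1,3-dioxolan-2-yl)hexanamide; 6 3,5-bis(benzyloxy)benzyl bromide
Product: 9 1-[3,5-bis(benzyloxy)phenyl]tridecane-2,8-dione, via benzylic Grignard reagent 7 (not isolated), via dioxolane benzyl ketone 8 (not isolated)
Conditions: 6 (1.6 equiv) added slowly to Mg turnings (4 equiv, I2-activated), 2-MeTHF, 0 °C; then 5, THF, −10 to 0 °C; then 2 M aqueous HCl, rt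
Reagents that add atoms: water, O
Why: Weinreb ketone synthesis followed by acetal hydrolysis: 7 adds once because the magnesium-chelated tetrahedral adduct does not collapse before the quench, and the aqueous HCl used for the quench then hydrolyses the dioxolane of 8 at room temperature, conditions to which aryl benzyl ethers are stable. Slow addition of 6 to excess magnesium in cold 2-methyltetrahydrofuran keeps the halide concentration low and so holds back Wurtz coupling.

Step 5
Reactants: 9 1-[3,5-bis(benzyloxy)phenyl]tridecane-2,8-dione
Product: 10 1-(3,5-dihydroxyphenyl)tridecane-2,8-dione
Conditions: H2 (1 atm), Pd/C (10 wt%), EtOAc–MeOH (1:1), rt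
Reagents that add atoms: none
Why: Catalytic hydrogenolysis of aryl benzyl ethers over palladium on carbon; the two ketones, neither of which has its carbonyl carbon on the ring, should not be reduced at one atmosphere in a neutral solvent, and the absence of base avoids aldol closure between C2 and C8.

Step 6
Reactants: 10 1-(3,5-dihydroxyphenyl)tridecane-2,8-dione
Product: 11 (2R)-1-(3,5-dihydroxyphenyl)-2-hydroxytridecan-8-one
Conditions: (R)-selective NADPH-dependent ketoreductase (chosen by panel screening), NADP+ (cat.), iPrOH (10% v/v), KH2PO4/K2HPO4 buffer (0.1 M, pH 7.0), MgSO4 (2 mM), DMSO (5% v/v), 30 °C
Reagents that add atoms: none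
Why: The enzyme binds NADPH and the substrate so that the C4 hydride of the dihydronicotinamide is delivered to one face of the bound carbonyl while the active-site tyrosine of the Ser–Tyr–Lys triad protonates the oxygen; NADP+ is returned to NADPH on the same enzyme by oxidation of isopropanol to acetone, and the large excess of isopropanol pulls the equilibrium towards the alcohol. The closest known reaction type is the ketoreductase reduction of 1-arylpropan-2-ones and of ketones with two large substituents under coupled-substrate cofactor recycling. No ring is closed and no skeletal bond is formed; only the C2–H bond is made. The new stereocentre at C2 is controlled by the enzyme alone: an anti-Prelog reductase of the Lactobacillus kefir type that seats the resorcinol-benzyl arm in its large pocket and the C3 chain in the second pocket delivers hydride to the Si face of C2, which gives the (R) alcohol. Two selectivities are needed, C2 over C8 and Si over Re. Both are secured by the same element of 10: the C2 carbonyl is one carbon from the arene, is the more electrophilic of the two because of the inductively withdrawing benzyl group, and is the one that sits over the nicotinamide when the resorcinol is anchored in the substrate pocket, whereas the C8 carbonyl lies between two flexible unbranched arms that offer no handle. The free phenols should make 10 soluble enough in buffer with a little DMSO and are not touched. Because reductases of both facial preferences exist in such panels, the member that is both (R)-selective and C2-selective is identified by screening against 10.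

Step 7
Reactants: 11 (2R)-1-(3,5-dihydroxyphenyl)-2-hydroxytridecan-8-one
Product: 12 5-[(2R)-2-acetoxy-8-oxotridecyl]-1,3-phenylene diacetate
Conditions: Ac2O (4 equiv), pyridine (6 equiv), DMAP (5 mol%), CH2Cl2, 0 °C to rt
Reagents that add atoms: acetic anhydride, CC(=O)OC(C)=O
Why: DMAP-catalysed acylation (nucleophilic catalysis through the N-acetylpyridinium ion) esterifies both phenols and the secondary alcohol; the C2–O bond is not broken, so the configuration is retained, and the dialkyl ketone at C8 does not form an enol acetate under these conditions.

Step 8
Reactants: 12 5-[(2R)-2-acetoxy-8-oxotridecyl]-1,3-phenylene diacetate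
Product: 13 (2R)-1-(3,5-dihydroxyphenyl)-8-oxotridecan-2-yl acetate
Conditions: pyrrolidine (2.3 equiv), MeCN, 0 °C; cold 0.5 M aqueous HCl wash
Reagents that add atoms: none
Why: Chemoselective aminolysis of aryl esters: phenoxide is a far better leaving group than a secondary alkoxide, so a secondary amine at 0 °C should cleave both aryl acetates and leave the C2 acetate in place. The cold dilute acid wash removes the amine and reverses any carbinolamine formed at C8.

## Compound list

1 | methyl 7-chloro-7-oxoheptanoate | COC(=O)CCCCCC(Cl)=O | starting material
2 | pentylmagnesium bromide | CCCCC[Mg]Br | starting material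
3 | methyl 7-oxododecanoate | CCCCCC(=O)CCCCCC(=O)OC | intermediate
4 | methyl 6-(2-pentyl-1,3-dioxolan-2-yl)hexanoate | CCCCCC1(CCCCCC(=O)OC)OCCO1 | intermediate
5 | N-methoxy-N-methyl-6-(2-pentyl-1,3-dioxolan-2-yl)hexanamide | CCCCCC1(CCCCCC(=O)N(C)OC)OCCO1 | intermediate
6 | 3,5-bis(benzyloxy)benzyl bromide | BrCc1cc(OCc2ccccc2)cc(OCc2ccccc2)c1 | starting material
7 | [3,5-bis(benzyloxy)benzyl]magnesium bromide | Br[Mg]Cc1cc(OCc2ccccc2)cc(OCc2ccccc2)c1 | intermediate (not isolated)
8 | 1-[3,5-bis(benzyloxy)phenyl]-7-(2-pentyl-1,3-dioxolan-2-yl)heptan-2-one | CCCCCC1(CCCCCC(=O)Cc2cc(OCc3ccccc3)cc(OCc3ccccc3)c2)OCCO1 | intermediate (not isolated)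
9 | 1-[3,5-bis(benzyloxy)phenyl]tridecane-2,8-dione | CCCCCC(=O)CCCCCC(=O)Cc1cc(OCc2ccccc2)cc(OCc2ccccc2)c1 | intermediate
10 | 1-(3,5-dihydroxyphenyl)tridecane-2,8-dione | CCCCCC(=O)CCCCCC(=O)Cc1cc(O)cc(O)c1 | intermediate
11 | (2R)-1-(3,5-dihydroxyphenyl)-2-hydroxytridecan-8-one | CCCCCC(=O)CCCCC[C@H](Cc1cc(O)cc(O)c1)O | intermediate
12 | 5-[(2R)-2-acetoxy-8-oxotridecyl]-1,3-phenylene diacetate | CCCCCC(=O)CCCCC[C@H](Cc1cc(OC(C)=O)cc(OC(C)=O)c1)OC(C)=O | intermediate
13 | (2R)-1-(3,5-dihydroxyphenyl)-8-oxotridecan-2-yl acetate | CCCCCC(=O)CCCCC[C@H](Cc1cc(O)cc(O)c1)OC(C)=O | target

## Step count and the least certain steps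

Total: 8 steps. Longest linear sequence: 8 steps (1 to 13); bromide 6 enters at step 4 as a commercial material.

**Key step (step 6).** The most likely failure is loss of site selectivity: a pocket wide enough for a ketone with two large substituents may also accept the mid-chain carbonyl, so hydride is transferred to C8 as well as, or in place of, C2. Prolonged exposure to excess isopropanol would then carry material on to the diol. Slow turnover with a substrate of this size is the lesser risk. The fallback removes the choice of carbonyl from the enzyme and leaves it only the choice of face. It sets out from 8, which is isolated by quenching step 4 with aqueous NH4Cl in place of HCl. Hydrogenolysis (H2, Pd/C, EtOAc) gives 1-(3,5-dihydroxyphenyl)-7-(2-pentyl-1,3-dioxolan-2-yl)heptan-2-one F1. The same reductase system, now offered a single carbonyl, gives 5-[(2R)-2-hydroxy-7-(2-pentyl-1,3-dioxolan-2-yl)heptyl]benzene-1,3-diol F2. Treatment with 1 M HCl in THF at room temperature then removes the dioxolane and returns to the route at 11.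

**Step 4.** The most likely failure is Wurtz homocoupling while 7 is being formed: the benzylic bromide alkylates Grignard reagent already present, which lowers the amount of nucleophile available for 5. The fallback replaces magnesium by zinc and the amide by a thioester, and sets out from 4 and 6. Saponification of 4 (LiOH, THF–water) gives 6-(2-pentyl-1,3-dioxolan-2-yl)hexanoic acid F3. Coupling with ethanethiol (EDC, DMAP, CH2Cl2) gives S-ethyl 6-(2-pentyl-1,3-dioxolan-2-yl)hexanethioate F4. Bromide 6 is inserted by zinc dust in THF containing LiCl to give [3,5-bis(benzyloxy)benzyl]zinc bromide F5, a reagent class that forms without homocoupling. Fukuyama coupling of F4 with F5 (PdCl2(PPh3)2, THF, rt) returns to the route at 8, and the acid stage of step 4 then gives 9.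

**Step 1.** The most likely failure is over-addition: if the catalysed coupling is slower than expected, for instance through local excess of 2 or a sluggish catalyst, the Grignard reagent adds to the newly formed ketone or to the methyl ester. The fallback stops the addition by chelation instead of by rate and sets out from 1. N,O-dimethylhydroxylamine hydrochloride and pyridine in CH2Cl2 at 0 °C give methyl 7-[methoxy(methyl)amino]-7-oxoheptanoate F6. One equivalent of 2 in THF at −78 °C then adds to the amide carbonyl, which is more reactive than the ester and is held as the stable magnesium chelate until the quench, and the route is rejoined at 3.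

**Step 8.** The most likely failure is incomplete discrimination between the esters: either slow aminolysis of the C2 acetate once the aryl esters are gone, or incomplete cleavage that leaves one aryl acetate. The fallback differentiates the oxygens by alkylation instead of by ester cleavage and sets out from 11. Benzyl bromide and K2CO3 in acetone alkylate only the phenoxide oxygens to give (2R)-1-[3,5-bis(benzyloxy)phenyl]-2-hydroxytridecan-8-one F7. Acetic anhydride, pyridine and DMAP give (2R)-1-[3,5-bis(benzyloxy)phenyl]-8-oxotridecan-2-yl acetate F8. Hydrogenolysis (H2, Pd/C, EtOAc) leaves the acetate and the ketone untouched and returns to the route at 13.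

## Further compounds

F1 | step 6 | 1-(3,5-dihydroxyphenyl)-7-(2-pentyl-1,3-dioxolan-2-yl)heptan-2-one | CCCCCC1(CCCCCC(=O)Cc2cc(O)cc(O)c2)OCCO1
F2 | step 6 | 5-[(2R)-2-hydroxy-7-(2-pentyl-1,3-dioxolan-2-yl)heptyl]benzene-1,3-diol | CCCCCC1(CCCCC[C@H](Cc2cc(O)cc(O)c2)O)OCCO1
F3 | step 4 | 6-(2-pentyl-1,3-dioxolan-2-yl)hexanoic acid | CCCCCC1(CCCCCC(=O)O)OCCO1
F4 | step 4 | S-ethyl 6-(2-pentyl-1,3-dioxolan-2-yl)hexanethioate | CCCCCC1(CCCCCC(=O)SCC)OCCO1
F5 | step 4 | [3,5-bis(benzyloxy)benzyl]zinc bromide | Br[Zn]Cc1cc(OCc2ccccc2)cc(OCc2ccccc2)c1
F6 | step 1 | methyl 7-[methoxy(methyl)amino]-7-oxoheptanoate | COC(=O)CCCCCC(=O)N(C)OC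
F7 | step 8 | (2R)-1-[3,5-bis(benzyloxy)phenyl]-2-hydroxytridecan-8-one | CCCCCC(=O)CCCCC[C@H](Cc1cc(OCc2ccccc2)cc(OCc2ccccc2)c1)O
F8 | step 8 | (2R)-1-[3,5-bis(benzyloxy)phenyl]-8-oxotridecan-2-yl acetate | CCCCCC(=O)CCCCC[C@H](Cc1cc(OCc2ccccc2)cc(OCc2ccccc2)c1)OC(C)=O
A1 | alternative 1 | methyl 2,4-dioxo-6-[(2R)-2-(tert-butyldimethylsilyloxy)-7-(2-pentyl-1,3-dioxolan-2-yl)heptyl]cyclohexane-1-carboxylate (ring stereocentres undefined) | CCCCCC1(OCCO1)CCCCC[C@H](CC1CC(=O)CC(=O)C1C(=O)OC)O[Si](C)(C)C(C)(C)C
A2 | alternative 1 | (R,E)-6-(tert-butyldimethylsilyloxy)-11-(2-pentyl-1,3-dioxolan-2-yl)undec-3-en-2-one | CCCCCC1(OCCO1)CCCCC[C@H](C/C=C/C(C)=O)O[Si](C)(C)C(C)(C)C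
A3 | alternative 2 | 2-{(2R)-1-[3,5-bis(benzyloxy)phenyl]-7-(2-pentyl-1,3-dioxolan-2-yl)heptan-2-yl}-4,4,5,5-tetramethyl-1,3,2-dioxaborolane | CCCCCC1(OCCO1)CCCCC[C@H](Cc1cc(OCc2ccccc2)cc(OCc2ccccc2)c1)B1OC(C)(C)C(C)(C)O1
A4 | alternative 2 | [5-(2-pentyl-1,3-dioxolan-2-yl)pentyl]lithium | [Li]CCCCCC1(CCCCC)OCCO1
A5 | alternative 2 | vinylboronic acid pinacol ester | C=CB1OC(C)(C)C(C)(C)O1
A6 | alternative 2 | 3,5-bis(benzyloxy)phenyl trifluoromethanesulfonate | O=S(=O)(Oc1cc(OCc2ccccc2)cc(OCc2ccccc2)c1)C(F)(F)F
A7 | alternative 3 | (2R)-1-[3,5-bis(benzyloxy)phenyl]-8-oxotridecan-2-yl acetate | CCCCCC(=O)CCCCC[C@H](Cc1cc(OCc2ccccc2)cc(OCc2ccccc2)c1)OC(C)=O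
A8 | alternative 3 | (2R)-1-[3,5-bis(benzyloxy)phenyl]-5-iodopentan-2-yl acetate | ICCC[C@H](Cc1cc(OCc2ccccc2)cc(OCc2ccccc2)c1)OC(C)=O
A9 | alternative 3 | oct-1-en-3-one | C=CC(=O)CCCCC
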